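Everything rests on cutting the bond between the carboxyl carbon and carbon 1 of ring B, the benzylic ring (carbon 1 C–CO2H, 2 C–OH, 3 C–CH3, 4 C–OH, 5 C–H, 6 C–CH2O–acyl; ring A is the acyl ring). What remains is the 3,5-dihydroxy-4-methylbenzyl ester of 2,4-dihydroxy-3,6-dimethylbenzoic acid, whose ring B has a mirror plane through carbons 3 and 6: carbons 1 and 5 are the same site, each ortho to one hydroxyl and para to the other, while carbon 5 of ring A, its only free position, is damped by the ester. One protecting-group-free, magnesium-mediated Kolbe–Schmitt carboxylation installs the acid last, so the phthalide-prone ortho-carboxy benzyl ester is never carried through other steps.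

Key step: step 5

Assumption: compound 1, methyl 3,5-dihydroxy-4-methylbenzoate, is bought as such (it is the plain methyl ester of the commercial acid), which keeps a labile silyl ester out of the route.

Step 1
Reactants: 1 methyl 3,5-dihydroxy-4-methylbenzoate
Product: 2 methyl 3,5-bis[(tert-butyldimethylsilyl)oxy]-4-methylbenzoate
Conditions: TBSCl (2.4 equiv), imidazole (5 equiv), DMF, rt
Reagents that add atoms: tert-butyldimethylsilyl chloride (TBSCl), CC(C)(C)[Si](C)(C)Cl
Why: Imidazole-promoted O-silylation of both phenols is routine even next to the ring methyl, and silyl ethers are chosen over benzyl ethers because the ester built in step 3 is itself benzylic and must later be unmasked without hydrogenolysis.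

Step 2
Reactants: 2 methyl 3,5-bis[(tert-butyldimethylsilyl)oxy]-4-methylbenzoate
Product: 3 {3,5-bis[(tert-butyldimethylsilyl)oxy]-4-methylphenyl}methanol
Conditions: i-Bu2AlH (2.5 equiv), CH2Cl2, −78 → 0 °C; aq. KNaC4H4O6
Reagents that add atoms: none
Why: Hydride reduction of the methyl ester to the primary benzylic alcohol with the electrophilic hydride i-Bu2AlH at low temperature should leave the two aryl silyl ethers untouched.

Step 3
Reactants: 3 {3,5-bis[(tert-butyldimethylsilyl)oxy]-4-methylphenyl}methanol, 4 2,4-dihydroxy-3,6-dimethylbenzoic acid
Product: 5 {3,5-bis[(tert-butyldimethylsilyl)oxy]-4-methylphenyl}methyl 2,4-dihydroxy-3,6-dimethylbenzoate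
Conditions: (3-ClC6H4)3P, DIAD, THF, 0 °C → rt (4 in slight excess, DIAD added last)
Reagents that add atoms: none
Why: Mitsunobu esterification forms the ester C–O bond by backside bimolecular displacement at the activated primary benzylic carbon by the carboxylate, so the doubly ortho-substituted carbonyl of ring A is never attacked, and with a weakly basic phosphine betaine the far more acidic carboxyl group of 4 should out-compete its two free phenols.

Step 4
Reactants: 5 {3,5-bis[(tert-butyldimethylsilyl)oxy]-4-methylphenyl}methyl 2,4-dihydroxy-3,6-dimethylbenzoate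
Product: 6 (3,5-dihydroxy-4-methylphenyl)methyl 2,4-dihydroxy-3,6-dimethylbenzoate
Conditions: Bu4NF (2.2 equiv), AcOH (2.5 equiv), THF, 0 °C
Reagents that add atoms: none
Why: Fluoride-induced cleavage of the two aryl silyl ethers under acetic acid buffering should free ring B without exposing the hindered benzylic ester to free phenoxide or to hydrogenolysis.

Step 5
Reactants: 6 (3,5-dihydroxy-4-methylphenyl)methyl 2,4-dihydroxy-3,6-dimethylbenzoate, 7 carbon dioxide
Product: 9 6-{[(2,4-dihydroxy-3,6-dimethylbenzoyl)oxy]methyl}-2,4-dihydroxy-3-methylbenzoic acid (target), via magnesium salicylate chelate of ring B 8 (not isolated)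
Conditions: Mg(OCH3)(OCO2CH3) (2 M in DMF, ca. 10 equiv), CO2 (1 atm), 110 °C; then ice-cold 1 M HCl, EtOAc
Reagents that add atoms: magnesium methoxide methyl carbonate, Mg(OCH3)(OCO2CH3), CO[Mg]OC(=O)OC (carrier that delivers the CO2 unit, O=C=O)
Why: In excess reagent the phenols are magnesium phenoxides, and the oxide on carbon 2 of ring B delivers CO2 from a magnesium-bound methyl carbonate to carbon 1 through a six-membered magnesium-bridged transition state; loss of the ring proton restores the arene as salicylate chelate 8, a thermodynamic sink that cold acid opens to 9. The closest known reaction type is the Kolbe–Schmitt-type ortho-carboxylation of 2,5-dialkylresorcinols with this reagent in hot DMF, which places the carboxyl between a hydroxyl and an alkyl group as required here. No ring is closed and no stereocentre is formed; the single new skeletal bond joins carbon 1 of ring B to the carboxyl carbon. Site selectivity comes from the substrate: carbons 1 and 5 of ring B are mirror images, carbon 3 carries methyl, a second carboxylation at carbon 5 is disfavoured once the first carboxylate withdraws from both ring B oxygens, and carbon 5 of ring A is a poor nucleophile because both ring A oxides are conjugated with the ester. Ring A is left unprotected on purpose, since as a chelated, doubly donor-substituted and doubly ortho-substituted benzoate its carbonyl should resist methanolysis and its carboxylate is a poor leaving group, while magnesium chelation of the new carboxylate and the cold acidic quench hold back 5-exo-tet closure to the phthalide and decarboxylation.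

Compound list
1 | methyl 3,5-dihydroxy-4-methylbenzoate | COC(=O)c1cc(O)c(C)c(O)c1 | starting material
2 | methyl 3,5-bis[(tert-butyldimethylsilyl)oxy]-4-methylbenzoate | COC(=O)c1cc(O[Si](C)(C)C(C)(C)C)c(C)c(O[Si](C)(C)C(C)(C)C)c1 | intermediate
3 | {3,5-bis[(tert-butyldimethylsilyl)oxy]-4-methylphenyl}methanol | OCc1cc(O[Si](C)(C)C(C)(C)C)c(C)c(O[Si](C)(C)C(C)(C)C)c1 | intermediate
4 | 2,4-dihydroxy-3,6-dimethylbenzoic acid | Cc1cc(O)c(C)c(O)c1C(=O)O | starting material
5 | {3,5-bis[(tert-butyldimethylsilyl)oxy]-4-methylphenyl}methyl 2,4-dihydroxy-3,6-dimethylbenzoate | Cc1cc(O)c(C)c(O)c1C(=O)OCc1cc(O[Si](C)(C)C(C)(C)C)c(C)c(O[Si](C)(C)C(C)(C)C)c1 | intermediate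
6 | (3,5-dihydroxy-4-methylphenyl)methyl 2,4-dihydroxy-3,6-dimethylbenzoate | Cc1cc(O)c(C)c(O)c1C(=O)OCc1cc(O)c(C)c(O)c1 | intermediate
7 | carbon dioxide | O=C=O | starting material
8 | magnesium chelate of 9: the ring B salicylate dianion (phenoxide next to the new carboxylate) bound to one magnesium dication, other phenols drawn protonated for simplicity | Cc1cc(O)c(C)c(O)c1C(=O)OCc1cc(O)c(C)c([O-])c1C(=O)[O-].[Mg+2] | intermediate
9 | 6-{[(2,4-dihydroxy-3,6-dimethylbenzoyl)oxy]methyl}-2,4-dihydroxy-3-methylbenzoic acid | Cc1cc(O)c(C)c(O)c1C(=O)OCc1cc(O)c(C)c(O)c1C(=O)O | target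

Total step count: 5. Longest linear sequence: 5 steps (1 → 2 → 3 → 5 → 6 → 9); 4 and 7 enter as purchased materials.

Steps most likely to fail

Step 5 (carboxylation). The carboxylation may stall on the phenoxide side of its equilibrium. The benzylic ester may be lost, either by methanolysis at the ring A carbonyl or by intramolecular displacement of the ring A carboxylate by the new ortho carboxylate. The new acid may also decarboxylate if the acidic work-up warms. Fallback: setting out from 6, the carbon is brought in as an aldehyde under non-basic, low-temperature conditions. Vilsmeier–Haack formylation (POCl3, DMF, CH3CN, 0 °C → rt, then water, 50 °C) at the same symmetry-equivalent ring B carbon should give (2-formyl-3,5-dihydroxy-4-methylphenyl)methyl 2,4-dihydroxy-3,6-dimethylbenzoate F1. Lindgren–Pinnick oxidation of F1 (NaClO2, NaH2PO4, 2-methyl-2-butene in large excess, t-BuOH–H2O, 0 °C → rt) then returns to the route at 9.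

Step 3 (Mitsunobu esterification). Competing O-alkylation of the ring A phenols by the activated benzylic alcohol, or consumption of the betaine by the phenols, may erode the esterification. Fallback: setting out from 3, Appel bromination (CBr4, PPh3, CH2Cl2, 0 °C) should give {[5-(bromomethyl)-2-methyl-1,3-phenylene]bis(oxy)}bis[tert-butyl(dimethyl)silane] F2. F2 alkylates the carboxylate of 4 (KHCO3, DMF, rt), conditions under which only the carboxylic acid is ionised, and rejoins the route at 5.

Step 2 (ester reduction). Partial loss or migration of an aryl silyl group under hydride or aluminium alkoxide, or stalling at the aldehyde, may occur. Fallback: setting out from 1, the order is inverted so that no silyl ether meets hydride. Reduction of the unprotected ester (LiAlH4, THF, reflux; dilute HCl work-up) should give 5-(hydroxymethyl)-2-methylbenzene-1,3-diol F3. Exhaustive silylation (TBSCl, imidazole, DMF, rt) gives tert-butyl({3,5-bis[(tert-butyldimethylsilyl)oxy]-4-methylphenyl}methoxy)dimethylsilane F4. Selective acid-catalysed methanolysis of the more acid-labile primary alkyl silyl ether (camphorsulfonic acid cat., CH3OH–CH2Cl2, 0 °C) returns to the route at 3.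

Further compounds
F1 | step 5 | (2-formyl-3,5-dihydroxy-4-methylphenyl)methyl 2,4-dihydroxy-3,6-dimethylbenzoate | Cc1cc(O)c(C)c(O)c1C(=O)OCc1cc(O)c(C)c(O)c1C=O
F2 | step 3 | {[5-(bromomethyl)-2-methyl-1,3-phenylene]bis(oxy)}bis[tert-butyl(dimethyl)silane] | Cc1c(O[Si](C)(C)C(C)(C)C)cc(CBr)cc1O[Si](C)(C)C(C)(C)C
F3 | step 2 | 5-(hydroxymethyl)-2-methylbenzene-1,3-diol | Cc1c(O)cc(CO)cc1O
F4 | step 2 | tert-butyl({3,5-bis[(tert-butyldimethylsilyl)oxy]-4-methylphenyl}methoxy)dimethylsilane | Cc1c(O[Si](C)(C)C(C)(C)C)cc(CO[Si](C)(C)C(C)(C)C)cc1O[Si](C)(C)C(C)(C)C
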